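The flavone is cut at the three bonds that radiate from C2 (to O1, C3 and C1'), because this lone sp2 carbon is all that separates ring B from the ring A ketone side chain; it can therefore enter as carbon monoxide. One palladium-catalysed carbonylative annulation merges an aryl iodide (ring B), CO and an ortho-hydroxyaryl methoxymethyl ketone (ring A with C4, C3 and the 3-methoxy group), forging all three bonds and closing ring C. The ketone has a single free phenol beside the future 8-methoxy group, which locks the 5,7,8 pattern. It is assembled by aryllithium acylation rather than through a fragile methoxyacetyl cation, and chelation-guided 5-O-demethylation finishes the synthesis.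

Key step: step 3

Remark: the target has no stereogenic element, so no SMILES carries a stereo descriptor. The sp3 centres of the transient intermediates form unselectively and vanish again. All four starting materials are taken to be catalogue chemicals.

Step 1
Reactants: 1 1,2,3,5-tetramethoxybenzene; 2 N,2-dimethoxy-N-methylacetamide
Product: 5 2-methoxy-1-(2,3,4,6-tetramethoxyphenyl)ethan-1-one, via aryllithium 3 (not isolated), via lithium hemiaminal adduct 4 (not isolated)
Conditions: n-BuLi (1.1 equiv), THF, 0 °C to rt; then 2 (1.2 equiv), −78 °C to 0 °C; 1 M HCl
Reagents that add atoms: none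
Why: Directed ortho-lithiation followed by Weinreb ketone synthesis: the two ring hydrogens of 1 are equivalent and each lies between two methoxy groups, so n-BuLi should give a single aryllithium, the chelated adduct 4 cannot add a second aryl group, and the sequence avoids a Friedel-Crafts methoxyacetyl cation, which sheds CO to a methoxymethyl cation and would alkylate the arene instead of acylating it.

Step 2
Reactants: 5 2-methoxy-1-(2,3,4,6-tetramethoxyphenyl)ethan-1-one
Product: 7 1-(2-hydroxy-3,4,6-trimethoxyphenyl)-2-methoxyethan-1-one, via aryloxydichloroborane chelate 6 (not isolated)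
Conditions: BCl3 (1.1 equiv, 1 M in CH2Cl2), CH2Cl2, −78 °C to 0 °C; H2O
Reagents that add atoms: none
Why: Chelation-directed aryl methyl ether cleavage with BCl3: boron bridges the ketone oxygen and an ortho methoxy oxygen and chloride removes the methyl group by SN2 attack, and of the two ortho ethers the one at C2, wedged between the acyl group and the 3-methoxy group and twisted out of conjugation, is the more Lewis basic and the more strained, so it should go first, while one equivalent of reagent at low temperature spares the 6-, 3-, 4- and side-chain ethers.

Step 3
Reactants: 7 1-(2-hydroxy-3,4,6-trimethoxyphenyl)-2-methoxyethan-1-one; 8 1-iodo-2,4-dimethoxybenzene; 9 carbon monoxide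
Product: 13 2-(2,4-dimethoxyphenyl)-3,5,7,8-tetramethoxy-4H-chromen-4-one (3,5,7,8,2',4'-hexamethoxyflavone), via aryl ester 10 (not isolated), via 1,3-diketone 11 (not isolated), via cyclic hemiketal 12 (not isolated)
Conditions: 8 (1.3 equiv), Pd(OAc)2 (5 mol %), 1,4-bis(diphenylphosphino)butane (10 mol %), DBU (3 equiv), CO (10 bar), dry DMAc, 110 °C; aqueous work-up, then crude in AcOH, cat. H2SO4, 80 °C
Reagents that add atoms: none
Why: Oxidative addition of 8 to zerovalent palladium (generated in the flask from Pd(OAc)2 and the diphosphine) and migratory insertion of CO give a divalent aroylpalladium iodide, which the DBU-generated phenoxide on C8a of 7 intercepts to give ester 10, thereby setting C1'–C2 and O1–C2. DBU then enolises the methoxymethyl ketone and C3 attacks the ester carbonyl in a Baker-Venkataraman acyl transfer, a 6-(enolendo)-exo-trig closure that forms C2–C3 and the ring C hemiketal 12; 12 may open to diketone 11 and close again through O1 on C2 (6-exo-trig), and E1cB loss of water, completed by the acid finish, delivers the pyranone. The closest known reaction type is the palladium-catalysed carbonylative coupling of aryl halides with 2-hydroxyacetophenones to flavones, and base-induced acyl transfer in omega-methoxy ketones is the classical entry to 3-methoxyflavones. No stereocentre is created in 13, since the sp3 centres of 11 and 12 are erased on dehydration. The step needs chemoselectivity for carbonylation and O-acylation over direct alpha-arylation or O-arylation, which CO pressure and the chelating diphosphine provide, and regioselectivity of ring closure, which 7 secures by offering only one free phenol, the one next to the future 8-methoxy group. The alpha-methoxy group makes the C3–H bonds more acidic than those of a plain acetophenone, and the weak C–I bond offsets the electron-rich, ortho-substituted nature of 8 in the oxidative addition.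

Step 4
Reactants: 13 2-(2,4-dimethoxyphenyl)-3,5,7,8-tetramethoxy-4H-chromen-4-one
Product: 15 2-(2,4-dimethoxyphenyl)-5-hydroxy-3,7,8-trimethoxy-4H-chromen-4-one (5-hydroxy-3,7,8,2',4'-pentamethoxyflavone), via boron chelate 14 (not isolated)
Conditions: BCl3 (1.5 equiv, 1 M in CH2Cl2), CH2Cl2, −78 °C to 0 °C; 1 M HCl, rt
Reagents that add atoms: none
Why: Chelation-directed peri demethylation with BCl3: the C4 carbonyl oxygen and the 5-methoxy oxygen hold boron in a six-membered chelate that activates only this methyl group towards chloride, the five-membered alternative through the 3-methoxy group is less favourable, the other four ethers have no carbonyl partner, and the mild aprotic conditions do not open ring C, so no Wessely-Moser drift to the 5,6,7 isomer is expected.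

Compound list
1 | 1,2,3,5-tetramethoxybenzene | COc1cc(OC)c(OC)c(OC)c1 | starting material
2 | N,2-dimethoxy-N-methylacetamide | COCC(=O)N(C)OC | starting material
3 | (2,3,4,6-tetramethoxyphenyl)lithium | [Li]c1c(OC)cc(OC)c(OC)c1OC | intermediate (not isolated)
4 | lithium 2-methoxy-1-[methoxy(methyl)amino]-1-(2,3,4,6-tetramethoxyphenyl)ethan-1-olate (racemic) | [Li]OC(COC)(N(C)OC)c1c(OC)cc(OC)c(OC)c1OC | intermediate (not isolated)
5 | 2-methoxy-1-(2,3,4,6-tetramethoxyphenyl)ethan-1-one | COCC(=O)c1c(OC)cc(OC)c(OC)c1OC | intermediate
6 | dichloro[2,3,5-trimethoxy-6-(methoxyacetyl)phenoxy]borane (carbonyl-chelated) | COCC(=O)c1c(OB(Cl)Cl)c(OC)c(OC)cc1OC | intermediate (not isolated)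
7 | 1-(2-hydroxy-3,4,6-trimethoxyphenyl)-2-methoxyethan-1-one | COCC(=O)c1c(O)c(OC)c(OC)cc1OC | intermediate (key-step precursor)
8 | 1-iodo-2,4-dimethoxybenzene | COc1ccc(I)c(OC)c1 | starting material
9 | carbon monoxide | [C-]#[O+] | starting material
10 | 2,3,5-trimethoxy-6-(methoxyacetyl)phenyl 2,4-dimethoxybenzoate | COCC(=O)c1c(OC(=O)c2ccc(OC)cc2OC)c(OC)c(OC)cc1OC | intermediate (not isolated)
11 | 1-(2,4-dimethoxyphenyl)-3-(2-hydroxy-3,4,6-trimethoxyphenyl)-2-methoxypropane-1,3-dione (racemic, enolisable) | COc1ccc(C(=O)C(OC)C(=O)c2c(O)c(OC)c(OC)cc2OC)c(OC)c1 | intermediate (not isolated)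
12 | 2-(2,4-dimethoxyphenyl)-2-hydroxy-3,5,7,8-tetramethoxychroman-4-one (mixture of stereoisomers) | COc1ccc(C2(O)Oc3c(OC)c(OC)cc(OC)c3C(=O)C2OC)c(OC)c1 | intermediate (not isolated)
13 | 2-(2,4-dimethoxyphenyl)-3,5,7,8-tetramethoxy-4H-chromen-4-one | COc1ccc(-c2oc3c(OC)c(OC)cc(OC)c3c(=O)c2OC)c(OC)c1 | intermediate (key-step product)
14 | 5-(dichloroboryloxy)-2-(2,4-dimethoxyphenyl)-3,7,8-trimethoxy-4H-chromen-4-one (C4 carbonyl-chelated) | COc1ccc(-c2oc3c(OC)c(OC)cc(OB(Cl)Cl)c3c(=O)c2OC)c(OC)c1 | intermediate (not isolated)
15 | 2-(2,4-dimethoxyphenyl)-5-hydroxy-3,7,8-trimethoxy-4H-chromen-4-one | COc1ccc(-c2oc3c(OC)c(OC)cc(O)c3c(=O)c2OC)c(OC)c1 | target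

Total step count: 4. Longest linear sequence: 4 steps (1 to 5 to 7 to 13 to 15).

Steps most likely to fail

Step 3.
- **Risk:** the hindered, internally hydrogen-bonded phenoxide may intercept the aroylpalladium species too slowly. Attack by traces of water or by DBU would then consume the acyl group while the catalyst decays to palladium metal. The acyl transfer or the dehydration may also stall.
- **Fallback:** the same three bonds are made without palladium or CO, with C2 coming from a carboxylic acid derivative. The detour sets out from 7, which is O-acylated with commercial 2,4-dimethoxybenzoyl chloride (pyridine, catalytic DMAP, CH2Cl2, rt) to give ester 10, now isolated. LiN(SiMe3)2 in THF (−78 °C to rt) brings about the Baker-Venkataraman shift to diketone 11. AcOH with catalytic H2SO4 at 80 °C cyclodehydrates it, and the route is rejoined at 13. This detour makes no compound beyond the list (entry F0).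

Step 2.
- **Risk:** discrimination between the two ortho methoxy groups may be incomplete, a second ortho cleavage may set in, or boron may be tied up by the side-chain ether. An NOE experiment on C5–H would tell the isomers apart: 7 has two flanking methoxy groups and the unwanted isomer has one.
- **Fallback:** selective dealkylation is replaced by selective alkylation. The detour sets out from 5, or from any mixture of partly cleaved ketones. Excess BCl3 (3 equiv, CH2Cl2, 0 °C to rt) strips both ortho methyl groups to give 1-(2,6-dihydroxy-3,4-dimethoxyphenyl)-2-methoxyethan-1-one F1. MeI (1.0 equiv) with K2CO3 in acetone at rt should then alkylate the exposed 6-hydroxyl next to C5–H. The 2-hydroxyl is walled in by the acyl group and the 3-methoxy group and stays chelated to the carbonyl, as is usual for the more hindered hydroxyl of 3-substituted 2,6-dihydroxyaryl ketones. The route is rejoined at 7.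

Step 4.
- **Risk:** further methyl groups may be lost, either at the 3-methoxy group through the five-membered chelate or at the crowded 8-methoxy group. The boron chelate may also hydrolyse sluggishly.
- **Fallback:** a redox route that uses the para relation of the 5- and 8-methoxy groups instead of Lewis acid chelation. The detour sets out from 13.
  - (NH4)2Ce(NO3)6 in MeCN/H2O at 0 °C removes both methyl groups oxidatively to give 2-(2,4-dimethoxyphenyl)-3,7-dimethoxy-4H-chromene-4,5,8-trione F2.
  - Na2S2O4 in EtOAc/H2O reduces the quinone to 2-(2,4-dimethoxyphenyl)-5,8-dihydroxy-3,7-dimethoxy-4H-chromen-4-one F3.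
  - MeI (1.0 equiv) with K2CO3 in acetone under argon should methylate only the unchelated 8-hydroxyl, because the 5-hydroxyl is locked in its hydrogen bond to the C4 carbonyl. The route is rejoined at 15.

Further compounds
F0 | step 3 | none | none
F1 | step 2 | 1-(2,6-dihydroxy-3,4-dimethoxyphenyl)-2-methoxyethan-1-one | COCC(=O)c1c(O)cc(OC)c(OC)c1O
F2 | step 4 | 2-(2,4-dimethoxyphenyl)-3,7-dimethoxy-4H-chromene-4,5,8-trione | COC1=CC(=O)C2=C(OC(c3ccc(OC)cc3OC)=C(OC)C2=O)C1=O
F3 | step 4 | 2-(2,4-dimethoxyphenyl)-5,8-dihydroxy-3,7-dimethoxy-4H-chromen-4-one | COc1ccc(-c2oc3c(O)c(OC)cc(O)c3c(=O)c2OC)c(OC)c1
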